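The constants of this flask were hidden from me, so I worked from the runs and chose one quantity to read from them: the odds with which Z ends up as J.

| flask | Z | E | time |
|---|---|---|---|
| south-east | 120 mM | 1.20 mM |  |
| east | 72.0 mM | 1.20 mM |  |
| south | 120 mM | 1.80 mM |  |
| north-east | 120 mM | 1.20 mM | 56 min |

- south-east run (time / min: [J] / mM): 0.80: 7.9; 2.4: 21.6; 4.6: 35.6; 7.3: 46.1; 10: 50.3; 14: 54.1
- east run (time / min: [J] / mM): 0.80: 5.5; 2.4: 14.0; 4.6: 22.4; 7.3: 29.6; 10: 30.7; 14: 32.4
- south run (time / min: [J] / mM): 0.80: 12.4; 2.4: 32.0; 4.6: 49.1; 7.3: 60.3; 10: 65.6; 14: 66.0

(each reading ± 0.6 mM)

- Overall: Z -> J, with E as catalyst.
- Constant volume, constant temperature.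
- The analysis sees a species whether free or bound.
- An order is taken over about fifteen percent of the charge, up and down.

* apparent order in [Z] of the starting rate, round the charge of the south-east run (the rate where two percent of its Z have turned into J) (one fixed amount of J, the same in the runs compared)
* apparent order in [E] of the starting rate, round the charge of the south-east run (the rate where two percent of its Z have turned into J)
* J in the north-east run at 56 min, as a share of the Z charged

I built a ladder of times, starting with the shortest. In the south-east run the readings at 4.6 min, 7.3 min and 10 min are evenly spaced, and the shrinking of the two gains between them gave a decay constant λ of 0.339 min⁻¹, which is a life of 2.95 min. The next rung was the time the opening rate of that run, read as 9.88 mM min⁻¹, needs to make the whole charge: 12.2 min. This is longer than the life, and the run stalled short of its charge, so I supposed that a side path takes Z without E.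

If both paths depend on Z in the same way, dividing one rate by the other removes Z, and the ratio of J to side product integrates to a constant. The closed form is the end odds φ, the final J over the Z that did not become J, a selectivity factor that should not depend on the charge and should grow in proportion to [E]. The east run supported the first claim, with 45.0 % of its charge as J at 14 min, against 45.1 % in the south-east run. Extending the south-east gain after 10 min with λ gave me an estimated final J of 55.4 mM, so I read φ, the end odds, as 0.858. The asked 56 min lies 14.3 lives past the last reading, so for the north-east run, with the same charge, I reckoned 46.2 %.

The forecast gave 47.5 %, with orders 0.88 in Z and 1.03 in E. Its ground differed from mine: “this isn't equilibrium: the catalyst is dying”.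

The north-east run gave 45.9 %, and the orders were 0.69 in Z and 1.0 in E, so the forecast's order in Z stood above the flask's.

    E + Z → J + E (150.6 L mol⁻¹ min⁻¹)
    2 Z ⇌ Z2, settled at all times (9.420 L mol⁻¹)
    Z → Ja (0.2130 min⁻¹)

Tying up 2 Z as Z2 made no difference to J in the north-east run at 56 min. For the south run, [E] is 1.50 times that of the south-east run, so the proportion to [E] gives an estimated φ of 1.29 and an estimated final J of 67.5 mM. That estimate stands 1.50 mM above the south reading of 66.0 mM at 14 min, which is 2.55 standard deviations.

(The earlier runs and the new flask stem from a simulated flask for substances that don't exist; noise was put on by code.)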